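**Retrosynthetic overview**
1. Gravicycle ⇒ macrocyclic aryl ketone (C=O at the carbinol carbon). The only stereocentre is set last, by asymmetric transfer hydrogenation of the unprotected triphenol.
2. Macrocyclic ketone ⇒ open-chain tetraphenol bromo-ketone (key C–O disconnection). A protecting-group-free Ullmann etherification closes the 22-membered ring: either of the two homotopic OH groups of the C2-symmetric 5-alkylresorcinol attacks the 4-bromo-3,5-dihydroxyaryl ketone, breaking the resorcinol's symmetry.
3. Tetraphenol ⇒ tetramethyl ether (one global BBr3) ⇒ Weinreb amide of 4-bromo-3,5-dimethoxybenzoic acid + C13 alkyl Grignard.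
4. C13 bromide ⇒ 3,5-dimethoxybenzylmagnesium chloride + 1,12-dibromododecane (mono-coupling of the symmetric dibromide).
5. Ring order: both benzene rings are bought intact; the only ring formed is the 22-membered macrocycle (step 5).

Assumption: compounds 1, 2 and 4 are catalogue materials, and the [C@H] centre of the target is read as R (OH > aryl > CH2 > H).

**Step 1**
Reactants: 1, 3,5-dimethoxybenzyl chloride; 2, 1,12-dibromododecane
Product: 3, 1-(13-bromotridecyl)-3,5-dimethoxybenzene
Conditions: 1, Mg, THF, 0 °C; then add to 2 (4 equiv), Li2CuCl4 (3 mol %), THF, −20 → 0 °C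
Reagents that add atoms: none (both carbon fragments are numbered reactants)
Why: Kochi-type Cu-catalysed sp3–sp3 Grignard/primary alkyl bromide coupling; the excess of symmetric dibromide limits double coupling, and using the benzylic chloride keeps Wurtz homocoupling low.

**Step 2**
Reactants: 4, 4-bromo-3,5-dimethoxybenzoic acid
Product: 5, 4-bromo-N,3,5-trimethoxy-N-methylbenzamide (Weinreb amide)
Conditions: CDI, CH2Cl2, rt; then MeNH(OMe)·HCl, rt
Reagents that add atoms: N,O-dimethylhydroxylamine hydrochloride, CNOC.Cl
Why: Standard acyl-imidazolide amidation to the Weinreb amide; the aryl bromide and methyl ethers are inert.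

**Step 3**
Reactants: 3, 1-(13-bromotridecyl)-3,5-dimethoxybenzene; 5, Weinreb amide
Product: 6, 1-(4-bromo-3,5-dimethoxyphenyl)-14-(3,5-dimethoxyphenyl)tetradecan-1-one
Conditions: 3, Mg (cat. I2), THF, 50 °C; then 5, THF, −10 → 0 °C; aq NH4Cl
Reagents that add atoms: none
Why: Weinreb ketone synthesis; the chelated tetrahedral intermediate prevents over-addition, and a primary alkyl Grignard does not exchange with the aryl bromide at ≤0 °C.

**Step 4**
Reactants: 6
Product: 7, 1-(4-bromo-3,5-dihydroxyphenyl)-14-(3,5-dihydroxyphenyl)tetradecan-1-one
Conditions: BBr3 (8 equiv), CH2Cl2, −78 °C → rt; MeOH, then H2O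
Reagents that add atoms: none
Why: Global Lewis-acid cleavage of the four aryl methyl ethers; the ketone, the aryl bromide and the alkyl chain are stable to BBr3, and no stereocentre exists yet that could ionise.

**Step 5 (key step)**
Reactants: 7
Product: 8, 1^5,3^2,3^6-trihydroxy-2-oxa-1(1,3),3(1,4)-dibenzenacycloheptadecaphan-4-one. This is a 22-membered meta,para-cyclophane. Ring A is a benzene bearing OH, O-aryl and the CH2 end of the chain in a 1,3,5 pattern. Ring B is a 2,6-dihydroxyphenyl ether carrying the C(=O)(CH2)13 bridge para to the ether oxygen.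
Conditions: CuI (1.5 equiv), picolinic acid (3 equiv), Cs2CO3 (8 equiv), degassed DMSO, 105 °C, Ar, syringe-pump addition of 7 over 24 h (final 2 mM); aq HCl work-up
Reagents that add atoms: none
Why: Proposed new method: Ullmann macro-etherification on a fully unprotected tetraphenol, with no direct precedent for an aryloxide attacking a C–Br flanked by two free phenoxides; the ring-B phenoxides are ortho to Br and cannot cyclise, so at 2 mM the only unimolecular pathway is delivery of a ring-A aryloxide (either homotopic OH gives the same product) through ArO–Cu(I) oxidative addition/reductive elimination at the para-acyl-activated C–Br; the closest known reactions are the Cu-mediated methoxylation/hydroxylation of 5-bromovanillin and 3,5-dibromo-4-hydroxybenzaldehyde (C–Br ortho to a free phenoxide) and Ullmann macrocyclisations of diaryl-ether cyclophanes; no stereocentre is formed.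

**Step 6**
Reactants: 8
Product: 9, gravicycle, (4R)-2-oxa-1(1,3),3(1,4)-dibenzenacycloheptadecaphane-1^5,3^2,3^6,4-tetrol (benzylic carbinol on ring B, R)
Conditions: RuCl(p-cymene)[(R,R)-TsDPEN] (2 mol %), HCO2H–Et3N (5:2), DMF, 40 °C
Reagents that add atoms: none (H only)
Why: Noyori–Ikariya asymmetric transfer hydrogenation of an aryl n-alkyl ketone; the (R,R)-catalyst gives the (R)-1-arylalkanol (the sense known for acetophenone and propiophenone), free phenols are tolerated in formic acid/triethylamine, and nothing afterwards can scramble the centre.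

**Compound list**
1 | 3,5-dimethoxybenzyl chloride | COc1cc(CCl)cc(OC)c1 | starting material (bulk aromatic intermediate)
2 | 1,12-dibromododecane | BrCCCCCCCCCCCCBr | starting material
3 | 1-(13-bromotridecyl)-3,5-dimethoxybenzene | COc1cc(CCCCCCCCCCCCCBr)cc(OC)c1 | intermediate
4 | 4-bromo-3,5-dimethoxybenzoic acid | COc1cc(C(=O)O)cc(OC)c1Br | starting material
5 | 4-bromo-N,3,5-trimethoxy-N-methylbenzamide | COc1cc(C(=O)N(C)OC)cc(OC)c1Br | intermediate
6 | 1-(4-bromo-3,5-dimethoxyphenyl)-14-(3,5-dimethoxyphenyl)tetradecan-1-one | COc1cc(CCCCCCCCCCCCCC(=O)c2cc(OC)c(Br)c(OC)c2)cc(OC)c1 | intermediate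
7 | 1-(4-bromo-3,5-dihydroxyphenyl)-14-(3,5-dihydroxyphenyl)tetradecan-1-one | Oc1cc(CCCCCCCCCCCCCC(=O)c2cc(O)c(Br)c(O)c2)cc(O)c1 | intermediate
8 | 1^5,3^2,3^6-trihydroxy-2-oxa-1(1,3),3(1,4)-dibenzenacycloheptadecaphan-4-one (achiral macrocyclic ketone) | Oc1cc2cc(c1)Oc1c(O)cc(cc1O)C(=O)CCCCCCCCCCCCC2 | intermediate
9 | gravicycle, (4R)-2-oxa-1(1,3),3(1,4)-dibenzenacycloheptadecaphane-1^5,3^2,3^6,4-tetrol | Oc1cc2cc(c1)Oc1c(O)cc(cc1O)[C@H](O)CCCCCCCCCCCCC2 | target

**Totals**
Total steps: 6. Longest linear sequence: 5 (steps 1, 3, 4, 5, 6).

**Steps most likely to fail, with fallbacks**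
1. Step 5. Risks are intermolecular etherification through the more acidic ring-B phenoxides, sluggish C–Br activation in the electron-rich dianion, and protodebromination. Fallback: carry ring B through the ring closure as its dimethyl ether. Demethylate 3 first to 5-(13-bromotridecyl)resorcinol, form its Grignard under transient O-silylation and add it to 5, cyclise the free resorcinol onto the 4-bromo-3,5-dimethoxyaryl ketone (a precedented hindered Ullmann), then BBr3 and the same final reduction. This costs one extra step.
2. Step 1. Risks are Wurtz homocoupling of the benzylic Grignard and double alkylation of the dibromide. Fallback: build 3 by Wittig olefination of 3,5-dimethoxybenzaldehyde with the ylide from (12-hydroxydodecyl)triphenylphosphonium bromide, then alkene hydrogenation and Appel bromination.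
3. Step 6. Risks are slow turnover or eroded ee on the electron-rich, triphenolic ketone. Fallback: silylate the three phenols (TBSCl), reduce with (S)-Me-CBS/BH3·SMe2 (which gives the R carbinol for aryl alkyl ketones), and desilylate with TBAF/AcOH.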